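**Retrosynthetic overview**
1. The orthoester cage is made last, from the 4,6,15-triol and trimethyl orthocinnamate; O1 stays silylated until the final step.
2. The triol comes from a Δ5 alkene: O4 (from face-selective dihydroxylation of a C4=C15 methylene) carries a Si–H tether that adds across C5=C6 and sets H5 and O6 syn to O4; the C4 carbonyl comes from allylic oxidation.
3. Ring A (C1–C2–C3–C4–C5–C10) comes from a cyclobutanol ring (C1–C2–C3–C4, carbinol C1 on quaternary C10): the C1–C4 bond is broken and C4 is joined to the alkenyl-triflate carbon C5, so the C10–C5 edge of ring B is inserted and the four-membered ring becomes six-membered with C1 as ketone.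
4. Enabling feature: the oxygenated C1 sits on quaternary C10, and C10 is flanked on its other side by C5, the carbonyl carbon of a 2-methylcyclohexanone (ring B is the carvone ring); C1–C4 can therefore be bought as cyclobutanone and attached by one aldol at C10.
5. Order of rings: ring B from (R)-carvone (C7 from the chiral pool, C10 set by the aldol), then the cyclobutane (step 2), then ring A by ring expansion (step 4), then the three orthoester rings (step 12).

Key step: step 4

Remark: atom labels follow eudesmane numbering (decalin C1–C10, C14 = CH3 on C10, C15 on C4, C11–C13 = isopropyl on C7; "15-nor" = C15 absent); the allylic alcohol formed in step 7 is taken on as a mixture of C4 epimers, which converge in the same flask.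

Step 1
Reactants: 1 (R)-(−)-carvone
Product: 2 (R)-carvotanacetone
Conditions: H2 (1 atm), RhCl(PPh3)3 (2 mol %), toluene, rt
Reagents that add atoms: none
Why: Homogeneous hydrogenation with RhCl(PPh3)3 should reduce the unhindered 1,1-disubstituted isopropenyl alkene and leave the conjugated trisubstituted enone alone, with C7 untouched.

Step 2
Reactants: 2 (R)-carvotanacetone; 3 cyclobutanone
Product: 5 (2R,5R)-2-(1-hydroxycyclobutyl)-2-methyl-5-(propan-2-yl)cyclohexan-1-one, via lithium enolate 4 (not isolated)
Conditions: LiBH(s-Bu)3, THF, −78 °C; then 3, −78 °C; AcOH quench at −78 °C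
Reagents that add atoms: none
Why: Conjugate hydride reduction gives the regiodefined tetrasubstituted enolate 4, and its aldol addition to the strained, electrophilic cyclobutanone should occur by axial attack on the face syn to the equatorial isopropyl group (the facial preference known from Robinson annulations of dihydrocarvone), which sets quaternary C10 with methyl trans to isopropyl.

Step 3
Reactants: 5 (2R,5R)-2-(1-hydroxycyclobutyl)-2-methyl-5-(propan-2-yl)cyclohexan-1-one
Product: 6 (3S,6R)-6-(1-hydroxycyclobutyl)-6-methyl-3-(propan-2-yl)cyclohex-1-en-1-yl trifluoromethanesulfonate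
Conditions: LDA (2.2 equiv), THF, −78 °C; then N-(5-chloropyridin-2-yl)bis(trifluoromethanesulfonimide), −78 °C; AcOH quench
Reagents that add atoms: N-(5-chloropyridin-2-yl)-1,1,1-trifluoro-N-(trifluoromethylsulfonyl)methanesulfonamide, O=S(=O)(N(c1ccc(Cl)cn1)S(=O)(=O)C(F)(F)F)C(F)(F)F
Why: Enol triflate formation: double deprotonation gives the alkoxide and the only possible ketone enolate (toward C6), whose O-sulfonylation fixes the future C5=C6 bond; the alkoxide should resist retro-aldol cleavage at −78 °C because that would regenerate strained cyclobutanone.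

Step 4
Reactants: 6 (3S,6R)-6-(1-hydroxycyclobutyl)-6-methyl-3-(propan-2-yl)cyclohex-1-en-1-yl trifluoromethanesulfonate
Product: 7 (7S,10S)-15-noreudesm-5-en-1-one
Conditions: CeCl3 (10 mol %), Bu4NCl (20 mol %), 9,10-diphenylanthracene (5 mol %), NiBr2(dme) (10 mol %), 4,4'-di-tert-butyl-2,2'-bipyridine (12 mol %), 2,4,6-collidine (1.5 equiv), MeCN, 400 nm LEDs, rt
Reagents that add atoms: none
Why: Proposed new method: the tetravalent cerium alkoxide of the tertiary cyclobutanol (cerium being re-oxidised through the diphenylanthracene electron shuttle) should release the alkoxy radical on ligand-to-metal charge transfer, and strain-driven β-scission of a ring C–C bond unveils the C1 ketone and a primary C4 radical; nickel, inserted into the C5–OTf bond before or after it captures this radical, then forms the C4–C5 bond by C(sp3)–C(sp2) reductive elimination, so that the four-membered ring C1–C4 is enlarged by C10 and C5 into ring A. The closest known reaction types are the alkoxy-radical two-carbon ring expansion of 1-alkenylcycloalkanols (β-scission, then radical recombination) and the cerium/nickel or photoredox/nickel ring-opening arylation of cycloalkanols. Ring A closes as a six-membered ring by reductive elimination from a seven-membered alkyl(alkenyl)nickel metallacycle, exo with respect to the C5=C6 bond. No stereocentre is created: C7 and quaternary C10 are carried through, and the triflate fixes the alkene at C5=C6. The step needs ring-bond scission instead of loss of the C10 radical with cyclobutanone, which about 26 kcal/mol of ring strain should secure, and the symmetry of the cyclobutanol makes both ring bonds give the same radical. It also needs nickel capture faster than hydrogen abstraction, which the position of the triflate carbon five atoms from the radical should favour.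

Step 5
Reactants: 7 (7S,10S)-15-noreudesm-5-en-1-one
Product: 8 (1S,7S,10S)-15-noreudesm-5-en-1-ol
Conditions: NaBH4, MeOH, 0 °C
Reagents that add atoms: none
Why: Borohydride reduction with hydride delivered anti to the axial C10 methyl (axial attack, as in 8a-methyl-octalin-1-ones with the same ring A) should give the equatorial C1 alcohol cis to the angular methyl.

Step 6
Reactants: 8 (1S,7S,10S)-15-noreudesm-5-en-1-ol
Product: 9 (1S,7S,10S)-1-(tert-butyldimethylsilyloxy)-15-noreudesm-5-ene
Conditions: TBSOTf, 2,6-lutidine, CH2Cl2, 0 °C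
Reagents that add atoms: tert-butyldimethylsilyl trifluoromethanesulfonate, CC(C)(C)[Si](C)(C)OS(=O)(=O)C(F)(F)F
Why: Silyl triflate silylation masks the hindered secondary O1 before the oxidations and the Si–H tether chemistry; no stereocentre is touched.

Step 7
Reactants: 9 (1S,7S,10S)-1-(tert-butyldimethylsilyloxy)-15-noreudesm-5-ene
Product: 11 (1S,7S,10S)-1-(tert-butyldimethylsilyloxy)-15-noreudesm-5-en-4-one, via allylic alcohol 10 (not isolated)
Conditions: SeO2 (0.3 equiv), t-BuOOH, CH2Cl2, rt; aqueous wash; then Dess–Martin periodinane, CH2Cl2, rt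
Reagents that add atoms: tert-butyl hydroperoxide, CC(C)(C)OO (terminal oxygen source); selenium dioxide, O=[Se]=O (catalytic oxygen carrier)
Why: Allylic oxidation with SeO2 (ene reaction, then [2,3]-sigmatropic shift) should occur at the CH2 on the more substituted end of the trisubstituted alkene, which is C4, and Dess–Martin oxidation of both alcohol epimers converges on the enone.

Step 8
Reactants: 11 (1S,7S,10S)-1-(tert-butyldimethylsilyloxy)-15-noreudesm-5-en-4-one
Product: 12 (1S,7S,10S)-1-(tert-butyldimethylsilyloxy)eudesma-4(15),5-diene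
Conditions: Ph3PCH3Br, KHMDS, THF, 0 °C to rt
Reagents that add atoms: methyltriphenylphosphonium bromide, C[P+](c1ccccc1)(c1ccccc1)c1ccccc1.[Br-]
Why: Wittig methylenation of the enone carbonyl installs C15 as the exocyclic methylene; the ylide is added at 0 °C to limit γ-deprotonation toward C7.

Step 9
Reactants: 12 (1S,7S,10S)-1-(tert-butyldimethylsilyloxy)eudesma-4(15),5-diene
Product: 13 (1S,4S,7S,10S)-1-(tert-butyldimethylsilyloxy)eudesm-5-ene-4,15-diol
Conditions: OsO4 (2 mol %), N-methylmorpholine N-oxide, acetone/H2O, 0 °C to rt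
Reagents that add atoms: N-methylmorpholine N-oxide, C[N+]1([O-])CCOCC1; water, O; osmium tetroxide, O=[Os](=O)(=O)=O (catalytic oxygen carrier)
Why: Upjohn dihydroxylation: osmium should attack the unhindered exocyclic alkene from the face opposite the axial C10 methyl (1,3-diaxial to C4), which places O4 equatorial and C15 axial, while the trisubstituted C5=C6 bond between quaternary C10 and the isopropyl-bearing C7 should react more slowly.

Step 10
Reactants: 13 (1S,4S,7S,10S)-1-(tert-butyldimethylsilyloxy)eudesm-5-ene-4,15-diol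
Product: 17 (1S,4S,5R,6R,7S,10S)-1-(tert-butyldimethylsilyloxy)eudesmane-4,6,15-triol, via trimethylsilyl ether 14 (not isolated), via hydrosilyl ether 15 (not isolated), via cyclic siloxane 16 (not isolated)
Conditions: Me3SiCl (1.05 equiv), Et3N, CH2Cl2, −78 °C; Me2SiHCl, Et3N, DMAP, 0 °C to rt; filter, concentrate; Pt2(dvtms)3 (1 mol %, dvtms = 1,3-divinyltetramethyldisiloxane), toluene, 60 °C; KF, KHCO3, 30% H2O2, THF/MeOH, rt
Reagents that add atoms: hydrogen peroxide, OO
Why: Intramolecular hydrosilylation (platinum-catalysed syn addition of Si–H, 5-endo mode of an allylic silyl ether) should deliver silicon to C6 and hydrogen to C5 from the face of the tethering O4, and Tamao–Fleming oxidation with retention turns C6–Si into C6–OH, so H5 (trans ring fusion) and the equatorial O6 are both set by the C4 stereocentre while fluoride removes the temporary trimethylsilyl group.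

Step 11
Reactants: 18 (E)-cinnamonitrile
Product: 20 trimethyl orthocinnamate, via imidate hydrochloride 19 (not isolated)
Conditions: HCl (g), MeOH (1.1 equiv), Et2O, 0 °C; then MeOH (excess), rt
Reagents that add atoms: methanol, CO
Why: Pinner reaction: HCl adds methanol to the nitrile to give the imidate salt, whose methanolysis gives the orthoester and ammonium chloride without involving the E alkene.

Step 12
Reactants: 17 (1S,4S,5R,6R,7S,10S)-1-(tert-butyldimethylsilyloxy)eudesmane-4,6,15-triol; 20 trimethyl orthocinnamate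
Product: 21 (1S,4S,5R,6R,7S,10S)-1-(tert-butyldimethylsilyloxy)eudesmane-4,6,15-triyl orthocinnamate
Conditions: camphorsulfonic acid (5 mol %), 4 Å molecular sieves, CH2Cl2, rt; Et3N quench
Reagents that add atoms: none
Why: Acid-catalysed orthoester exchange: the equatorial O4 and O6 and the axial C15–OH of the rigid trans-decalin replace the three methoxy groups, and the configuration of the new orthoester carbon is dictated by the cage (only one is possible).

Step 13
Reactants: 21 (1S,4S,5R,6R,7S,10S)-1-(tert-butyldimethylsilyloxy)eudesmane-4,6,15-triyl orthocinnamate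
Product: 22 CNP0190302.1
Conditions: Bu4NF, THF, rt to 40 °C; aqueous work-up, chromatography on Et3N-buffered silica
Reagents that add atoms: none
Why: Fluoride-mediated desilylation frees O1, and the orthoester is stable to fluoride and base, so the acid-sensitive cage should survive.

**Compound list**
1 | (R)-(−)-carvone, (5R)-2-methyl-5-(prop-1-en-2-yl)cyclohex-2-en-1-one | CC(=C)[C@@H]1CC=C(C)C(=O)C1 | starting material
2 | (R)-carvotanacetone, (5R)-2-methyl-5-(propan-2-yl)cyclohex-2-en-1-one | CC(C)[C@@H]1CC=C(C)C(=O)C1 | intermediate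
3 | cyclobutanone | O=C1CCC1 | starting material
4 | lithium (5R)-2-methyl-5-(propan-2-yl)cyclohex-1-en-1-olate (not isolated) | [Li+].CC(C)[C@@H]1CCC(C)=C([O-])C1 | intermediate
5 | (2R,5R)-2-(1-hydroxycyclobutyl)-2-methyl-5-(propan-2-yl)cyclohexan-1-one (cyclobutyl cis to isopropyl) | CC(C)[C@@H]1CC[C@](C)(C2(O)CCC2)C(=O)C1 | intermediate
6 | (3S,6R)-6-(1-hydroxycyclobutyl)-6-methyl-3-(propan-2-yl)cyclohex-1-en-1-yl trifluoromethanesulfonate | CC(C)[C@@H]1CC[C@](C)(C2(O)CCC2)C(OS(=O)(=O)C(F)(F)F)=C1 | intermediate
7 | (7S,10S)-15-noreudesm-5-en-1-one, (6S,8aS)-8a-methyl-6-(propan-2-yl)-3,4,6,7,8,8a-hexahydronaphthalen-1(2H)-one | CC(C)[C@@H]1CC[C@]2(C)C(=O)CCCC2=C1 | intermediate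
8 | (1S,7S,10S)-15-noreudesm-5-en-1-ol (OH cis to C14) | CC(C)[C@@H]1CC[C@]2(C)[C@@H](O)CCCC2=C1 | intermediate
9 | (1S,7S,10S)-1-(tert-butyldimethylsilyloxy)-15-noreudesm-5-ene | CC(C)[C@@H]1CC[C@]2(C)[C@@H](O[Si](C)(C)C(C)(C)C)CCCC2=C1 | intermediate
10 | (1S,7S,10S)-1-(tert-butyldimethylsilyloxy)-15-noreudesm-5-en-4-ol, mixture of C4 epimers (not isolated) | CC(C)[C@@H]1CC[C@]2(C)[C@@H](O[Si](C)(C)C(C)(C)C)CCC(O)C2=C1 | intermediate
11 | (1S,7S,10S)-1-(tert-butyldimethylsilyloxy)-15-noreudesm-5-en-4-one | CC(C)[C@@H]1CC[C@]2(C)[C@@H](O[Si](C)(C)C(C)(C)C)CCC(=O)C2=C1 | intermediate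
12 | (1S,7S,10S)-1-(tert-butyldimethylsilyloxy)eudesma-4(15),5-diene | CC(C)[C@@H]1CC[C@]2(C)[C@@H](O[Si](C)(C)C(C)(C)C)CCC(=C)C2=C1 | intermediate
13 | (1S,4S,7S,10S)-1-(tert-butyldimethylsilyloxy)eudesm-5-ene-4,15-diol (O4 trans to C14) | CC(C)[C@@H]1CC[C@]2(C)[C@@H](O[Si](C)(C)C(C)(C)C)CC[C@@](O)(CO)C2=C1 | intermediate
14 | 15-O-trimethylsilyl ether of 13 (not isolated) | CC(C)[C@@H]1CC[C@]2(C)[C@@H](O[Si](C)(C)C(C)(C)C)CC[C@@](O)(CO[Si](C)(C)C)C2=C1 | intermediate
15 | 4-O-dimethylsilyl (Si–H) ether of 14 (not isolated) | CC(C)[C@@H]1CC[C@]2(C)[C@@H](O[Si](C)(C)C(C)(C)C)CC[C@@](O[SiH](C)C)(CO[Si](C)(C)C)C2=C1 | intermediate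
16 | cyclic siloxane with O4–SiMe2–C6 bridge, H5 and Si cis to O4 (not isolated) | CC(C)[C@@H]1CC[C@@]2(C)[C@@H]3[C@@H]1[Si](C)(C)O[C@@]3(CO[Si](C)(C)C)CC[C@@H]2O[Si](C)(C)C(C)(C)C | intermediate
17 | (1S,4S,5R,6R,7S,10S)-1-(tert-butyldimethylsilyloxy)eudesmane-4,6,15-triol | CC(C)[C@@H]1CC[C@@]2(C)[C@H]([C@@H]1O)[C@](O)(CO)CC[C@@H]2O[Si](C)(C)C(C)(C)C | intermediate
18 | (E)-cinnamonitrile | N#C/C=C/c1ccccc1 | starting material
19 | methyl (E)-3-phenylprop-2-enimidate hydrochloride (not isolated) | COC(=[NH2+])/C=C/c1ccccc1.[Cl-] | intermediate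
20 | trimethyl orthocinnamate, (E)-(3,3,3-trimethoxyprop-1-en-1-yl)benzene | COC(OC)(OC)/C=C/c1ccccc1 | intermediate
21 | (1S,4S,5R,6R,7S,10S)-1-(tert-butyldimethylsilyloxy)eudesmane-4,6,15-triyl orthocinnamate | CC(C)[C@@H]1CC[C@@]2(C)[C@@H]3[C@@H]1O[C@]1(/C=C/c4ccccc4)OC[C@@]3(CC[C@@H]2O[Si](C)(C)C(C)(C)C)O1 | intermediate
22 | CNP0190302.1, (1S,4S,5R,6R,7S,10S)-eudesmane-1,4,6,15-tetrol 4,6,15-orthocinnamate | CC(C)[C@@H]1CC[C@@]2(C)[C@@H]3[C@@H]1O[C@]1(/C=C/c4ccccc4)OC[C@@]3(CC[C@@H]2O)O1 | target

**Step count**
Total: 13 steps. Longest linear sequence: 12 steps (1, 2, 3, 4, 5, 6, 7, 8, 9, 10, 12, 13 from (R)-carvone); step 11 is a one-step side branch.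

**Steps most likely to fail**

Step 4. The alkoxy radical may fragment at the exocyclic C1–C10 bond with loss of cyclobutanone, the C4 radical may abstract hydrogen before nickel captures it, or the triflate may be reduced. The fallback performs the same ring enlargement in two known steps and sets out from 6. A hypoiodite (alkoxy radical) fragmentation with PhI(OAc)2 and I2 under visible light in CH2Cl2 should open the cyclobutanol to (3S,6S)-6-(4-iodobutanoyl)-6-methyl-3-(propan-2-yl)cyclohex-1-en-1-yl trifluoromethanesulfonate F1. Intramolecular nickel-catalysed reductive cross-electrophile coupling of the primary iodide with the alkenyl triflate (NiBr2(dme), 4,4'-di-tert-butyl-2,2'-bipyridine, Zn, DMA) should then close ring A and come back to the route at 7.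

Step 10. The 5-endo hydrosilylation may be too slow at the hindered trisubstituted alkene, leading to alkene migration or loss of the silyl tether, or the C–Si oxidation may stall. The fallback sets out from 13 and replaces silicon delivery by oxygen delivery. Selective acetylation of the primary alcohol (Ac2O, pyridine) should give the 15-acetate of 13 F2. Epoxidation with VO(acac)2 and t-BuOOH, directed by the free tertiary allylic O4–H, should give the 5,6-epoxide syn to O4 F3. Reductive opening with Cp2TiCl (trivalent titanium, from Cp2TiCl2 and Mn) and 1,4-cyclohexadiene should break the C5–O bond and transfer hydrogen to the tertiary C5 radical anti to the C10 methyl, giving the 4,6-diol 15-acetate F4. Methanolysis (K2CO3, MeOH) comes back to the route at 17.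

Step 9. Osmium may also attack the C5=C6 bond of the diene, or the facial selectivity at C4 may be poor. The fallback sets out from 11 and makes the C4 alkene electron-rich so that chemoselectivity is electronic. A Wittig reaction with methoxymethylenetriphenylphosphorane (from (methoxymethyl)triphenylphosphonium chloride and KHMDS) should give the methyl enol ether (1S,7S,10S)-1-(tert-butyldimethylsilyloxy)-15-methoxyeudesma-4(15),5-diene F5. Epoxidation of the enol ether with dimethyldioxirane from the face opposite the C10 methyl, followed by hydrolysis (Rubottom-type oxidation), should give the α-hydroxy aldehyde (1S,4S,7S,10S)-1-(tert-butyldimethylsilyloxy)-4-hydroxyeudesm-5-en-15-al F6. NaBH4 reduction comes back to the route at 13.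

**Further compounds**
F1 | step 4 | (3S,6S)-6-(4-iodobutanoyl)-6-methyl-3-(propan-2-yl)cyclohex-1-en-1-yl trifluoromethanesulfonate | CC(C)[C@@H]1CC[C@](C)(C(=O)CCCI)C(OS(=O)(=O)C(F)(F)F)=C1
F2 | step 10 | 15-acetate of 13 | CC(C)[C@@H]1CC[C@]2(C)[C@@H](O[Si](C)(C)C(C)(C)C)CC[C@@](O)(COC(C)=O)C2=C1
F3 | step 10 | 5,6-epoxide of F2, epoxide oxygen cis to O4 | CC(C)[C@@H]1CC[C@@]2(C)[C@@]3(O[C@H]13)[C@](O)(COC(C)=O)CC[C@@H]2O[Si](C)(C)C(C)(C)C
F4 | step 10 | 15-acetate of 17 | CC(C)[C@@H]1CC[C@@]2(C)[C@H]([C@@H]1O)[C@](O)(COC(C)=O)CC[C@@H]2O[Si](C)(C)C(C)(C)C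
F5 | step 9 | (1S,7S,10S)-1-(tert-butyldimethylsilyloxy)-15-methoxyeudesma-4(15),5-diene, E/Z mixture | CC(C)[C@@H]1CC[C@]2(C)[C@@H](O[Si](C)(C)C(C)(C)C)CCC(=COC)C2=C1
F6 | step 9 | (1S,4S,7S,10S)-1-(tert-butyldimethylsilyloxy)-4-hydroxyeudesm-5-en-15-al | CC(C)[C@@H]1CC[C@]2(C)[C@@H](O[Si](C)(C)C(C)(C)C)CC[C@@](O)(C=O)C2=C1
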